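**Retrosynthetic overview**
1. Target ⇐ desilylation/ester release ⇐ C12 ketone reduction ⇐ selenolactonisation–selenoxide elimination of a 1(10)-ene 19-acid (lactone and C1=C2 last).
2. Ring B ⇐ Pd-catalysed reductive Heck cyclisation of a C10 vinyl bromide onto the C9=C11 enone (C9–C10), after C5–C6 is made by Ireland–Claisen rearrangement of the ester that joins the two fragments.
3. Fragment 1 (rings C/D acid 16) ⇐ gold-catalysed 5-exo-dig cyclisation of an enediol bis-silyl ether onto a propargyl group (ring D, C13); C8 from a Johnson–Claisen rearrangement of a CBS-derived cyclohexenol.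
4. Fragment 2 (ring A alcohol 29) ⇐ Diels–Alder adduct → dienone → Cu-catalysed desymmetrising borylation/oxidation → α-bromination → CBS reduction.
5. Ring order: C (from cyclohexane-1,3-dione) and A (Diels–Alder) in parallel, then D (Au), B (Pd), lactone.

Assumption: simple alcohols, silylating agents and other heteroatom donors are treated as reagents; from compound 30 on, gibberellane numbering (C1–C19) is used with α/β as in the usual gibberellin drawing (3β-O, 4β-Me/4α-carboxyl, 5β-H, 6β-carboxyl, 9β-H, 10α-O, the 8/13 bridge as in the target, and 12α-O meaning the 12-oxygen 1,3-syn to the C9–C10 bond and anti to the C13–C16 bond).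

**Fragment 1 (rings C/D)**

Step 1
Reactants: 1 cyclohexane-1,3-dione
Product: 2 3-ethoxycyclohex-2-en-1-one
Conditions: EtOH, TsOH (cat.), toluene, reflux, Dean–Stark
Reagents that add atoms: ethanol CCO
Why: Acid-catalysed vinylogous esterification of the enolised 1,3-dione with azeotropic water removal gives the Stork–Danheiser substrate.

Step 2
Reactants: 2 3-ethoxycyclohex-2-en-1-one; 3 3-bromoprop-1-yne (propargyl bromide)
Product: 6 3-(prop-2-yn-1-yl)cyclohex-2-en-1-one, via Grignard reagent 4 (not isolated), via tertiary allylic alcohol 5 (not isolated)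
Conditions: 3, Mg, HgCl2 (cat.), Et2O, 0 °C; add 2, −78 to 0 °C; then 1 M HCl, 0 °C
Reagents that add atoms: none
Why: Stork–Danheiser sequence in which the propargyl/allenyl Grignard reagent adds 1,2 to the vinylogous ester carbonyl through its allenyl form (giving the propargyl carbinol) and mild acid hydrolysis of the enol ether with loss of water transposes the enone.

Step 3
Reactants: 6 3-(prop-2-yn-1-yl)cyclohex-2-en-1-one
Product: 7 (1R)-3-(prop-2-yn-1-yl)cyclohex-2-en-1-ol
Conditions: (S)-Me-CBS (20 mol%), catecholborane, toluene, −78 °C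
Reagents that add atoms: none
Why: Corey–Bakshi–Shibata reduction with the alkenyl side as the large group delivers hydride to one face and sets the (R)-carbinol that later relays chirality to C8, while catecholborane at −78 °C leaves the alkyne untouched.

Step 4
Reactants: 7 (1R)-3-(prop-2-yn-1-yl)cyclohex-2-en-1-ol; 8 1,1,1-trimethoxyethane
Product: 10 methyl 2-[(1S)-1-(prop-2-yn-1-yl)cyclohex-2-en-1-yl]acetate, via ketene acetal 9 (not isolated)
Conditions: 8 (6 equiv), EtCO2H (cat.), xylene, 140 °C, MeOH distilled off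
Reagents that add atoms: none
Why: Johnson–Claisen rearrangement, a suprafacial [3,3] shift that delivers the CH2CO2Me unit to the face of C8 from which the C–O bond departs, creates the quaternary centre C8 by chirality transfer and moves the alkene to C9=C11.

Step 5
Reactants: 10 methyl 2-[(1S)-1-(prop-2-yn-1-yl)cyclohex-2-en-1-yl]acetate
Product: 11 methyl 2-[(1S)-4-oxo-1-(prop-2-yn-1-yl)cyclohex-2-en-1-yl]acetate
Conditions: CrO3, 3,5-dimethylpyrazole, CH2Cl2, −20 °C
Reagents that add atoms: chromium trioxide O=[Cr](=O)=O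
Why: Allylic C–H oxidation (CrO3–dimethylpyrazole) attacks the only allylic methylene, C12, because the other allylic position C8 is quaternary, giving the 4,4-disubstituted enone.

Step 6
Reactants: 11 methyl 2-[(1S)-4-oxo-1-(prop-2-yn-1-yl)cyclohex-2-en-1-yl]acetate
Product: 13 methyl 2-[(1R,5RS)-5-[(tert-butyldimethylsilyl)oxy]-4-oxo-1-(prop-2-yn-1-yl)cyclohex-2-en-1-yl]acetate, via silyl dienol ether 12 (not isolated)
Conditions: TBSOTf, Et3N, CH2Cl2, 0 °C; then mCPBA, NaHCO3, CH2Cl2, −20 °C to rt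
Reagents that add atoms: tert-butyldimethylsilyl triflate CC(C)(C)[Si](C)(C)OS(=O)(=O)C(F)(F)F; 3-chloroperbenzoic acid OOC(=O)c1cccc(Cl)c1
Why: Rubottom oxidation, in which soft enolisation can only go toward C13 (no γ-hydrogen at quaternary C8) and the electron-rich enol double bond is epoxidised and rearranges with silyl transfer to the α'-silyloxy ketone; the C13 configuration is irrelevant because C13 is planarised in step 7.

Step 7
Reactants: 13 methyl 2-[(1R,5RS)-5-[(tert-butyldimethylsilyl)oxy]-4-oxo-1-(prop-2-yn-1-yl)cyclohex-2-en-1-yl]acetate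
Product: 15 methyl 2-[(1R,5S)-5-[(tert-butyldimethylsilyl)oxy]-6-methylidene-4-oxobicyclo[3.2.1]oct-2-en-1-yl]acetate, via bis-silyl enediol ether 14 (not isolated)
Conditions: TBSOTf, Et3N, CH2Cl2, 0 °C; then [Au(PPh3)(NCMe)]SbF6 (5 mol%), CH2Cl2/MeOH 10:1, 25 °C
Reagents that add atoms: none
Why: Proposed new method: monovalent-gold π-activation of the terminal alkyne lets the ene-1,2-diol bis(silyl ether) attack through C13 in a 5-exo-dig anti-carboauration (the only geometry the C8 propargyl tether allows, so C13 is fixed by C8 and both C13 epimers of 13 converge), the allyl-stabilised silyloxocarbenium ion then loses its silyl group to methanol and protodeauration leaves the exocyclic methylene, so ring D, the C13–C16 bond and the bridgehead carbinol form in one step; the closest known reaction type is the gold-catalysed Conia-ene-type carbocyclisation of simple silyl enol ethers onto alkynes, not shown for an α-silyloxy (enediol) nucleophile that creates a fully substituted oxygenated bridgehead.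

Step 8
Reactants: 15 methyl 2-[(1R,5S)-5-[(tert-butyldimethylsilyl)oxy]-6-methylidene-4-oxobicyclo[3.2.1]oct-2-en-1-yl]acetate
Product: 16 2-[(1R,5S)-5-[(tert-butyldimethylsilyl)oxy]-6-methylidene-4-oxobicyclo[3.2.1]oct-2-en-1-yl]acetic acid
Conditions: LiOH, THF/H2O, 0 °C to rt; then 1 M HCl to pH 3
Reagents that add atoms: lithium hydroxide [Li+].[OH-]
Why: Saponification of the unhindered methyl ester is safe because the enone has no enolisable or epimerisable position and the bridgehead silyl ether resists cold hydroxide.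

**Fragment 2 (ring A)**

Step 9
Reactants: 17 (3E)-4-methoxybut-3-en-2-one
Product: 18 (E)-1-methoxy-3-(trimethylsilyloxy)buta-1,3-diene
Conditions: Me3SiCl, Et3N, ZnCl2 (cat.), benzene, 40 °C
Reagents that add atoms: chlorotrimethylsilane C[Si](C)(C)Cl
Why: O-Silylation of the enolised vinylogous ester is the standard Danishefsky diene synthesis.

Step 10
Reactants: 19 2-methylprop-2-enoyl chloride
Product: 20 tert-butyl 2-methylprop-2-enoate
Conditions: t-BuOH, Et3N, DMAP (cat.), CH2Cl2, 0 °C to rt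
Reagents that add atoms: tert-butanol CC(C)(C)O
Why: DMAP-catalysed acylation installs the bulky tert-butyl ester that later steers the borylation and can be removed without base.

Step 11
Reactants: 18 (E)-1-methoxy-3-(trimethylsilyloxy)buta-1,3-diene; 20 tert-butyl 2-methylprop-2-enoate
Product: 22 tert-butyl 1-methyl-4-oxocyclohex-2-ene-1-carboxylate (racemic), via Diels–Alder cycloadduct 21 (not isolated)
Conditions: toluene, 130 °C, sealed tube; then 0.1 M HCl, THF, 0 °C
Reagents that add atoms: none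
Why: Diels–Alder reaction with diene-controlled regiochemistry (the methoxy carbon bonds to the ester-bearing carbon), then enol ether hydrolysis and β-elimination of methanol, gives the 4,4-disubstituted cyclohexenone whose stereocentre is erased in step 12.

Step 12
Reactants: 22 tert-butyl 1-methyl-4-oxocyclohex-2-ene-1-carboxylate
Product: 23 tert-butyl 1-methyl-4-oxocyclohexa-2,5-diene-1-carboxylate
Conditions: DDQ, 1,4-dioxane, 100 °C
Reagents that add atoms: none
Why: DDQ dehydrogenation of the saturated side gives the achiral, prochiral cross-conjugated dienone.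

Step 13
Reactants: 23 tert-butyl 1-methyl-4-oxocyclohexa-2,5-diene-1-carboxylate
Product: 24 tert-butyl (1R,6S)-1-methyl-4-oxo-6-(4,4,5,5-tetramethyl-1,3,2-dioxaborolan-2-yl)cyclohex-2-ene-1-carboxylate
Conditions: CuCl (5 mol%), DTBM-SEGPHOS (6 mol%, the enantiomer that gives the 1R,6S boronate), NaOt-Bu (10 mol%), B2pin2, MeOH, THF, −20 °C
Reagents that add atoms: bis(pinacolato)diboron CC1(C)OB(OC1(C)C)B1OC(C)(C)C(C)(C)O1
Why: Copper-catalysed asymmetric conjugate borylation used as a desymmetrisation, in which the chiral copper–boryl species adds to one enantiotopic enone arm on the face anti to the bulky tert-butyl ester and so sets C3 and the quaternary C4 with boron cis to the methyl group.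

Step 14
Reactants: 24 tert-butyl (1R,6S)-1-methyl-4-oxo-6-(4,4,5,5-tetramethyl-1,3,2-dioxaborolan-2-yl)cyclohex-2-ene-1-carboxylate
Product: 25 tert-butyl (1S,6S)-6-hydroxy-1-methyl-4-oxocyclohex-2-ene-1-carboxylate
Conditions: 30% H2O2, pH 7 phosphate buffer, THF, 0 °C
Reagents that add atoms: hydrogen peroxide OO
Why: Stereoretentive C–B oxidation (1,2-boronate shift) gives the β-hydroxy ketone with the C3 oxygen cis to the C4 methyl, buffered to avoid β-elimination.

Step 15
Reactants: 25 tert-butyl (1S,6S)-6-hydroxy-1-methyl-4-oxocyclohex-2-ene-1-carboxylate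
Product: 26 tert-butyl (1S,6S)-6-[(tert-butyldimethylsilyl)oxy]-1-methyl-4-oxocyclohex-2-ene-1-carboxylate
Conditions: TBSOTf, 2,6-lutidine, CH2Cl2, −78 to 0 °C
Reagents that add atoms: tert-butyldimethylsilyl triflate CC(C)(C)[Si](C)(C)OS(=O)(=O)C(F)(F)F
Why: Silyl ether formation blocks retro-aldol and elimination of the β-hydroxy carbonyl unit through all later basic steps.

Step 16
Reactants: 26 tert-butyl (1S,6S)-6-[(tert-butyldimethylsilyl)oxy]-1-methyl-4-oxocyclohex-2-ene-1-carboxylate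
Product: 28 tert-butyl (1S,6S)-3-bromo-6-[(tert-butyldimethylsilyl)oxy]-1-methyl-4-oxocyclohex-2-ene-1-carboxylate, via dibromide 27 (not isolated)
Conditions: Br2, CH2Cl2, 0 °C; then Et3N, 0 °C to rt
Reagents that add atoms: bromine BrBr
Why: Bromine addition to the enone double bond followed by E1cB loss of HBr through the acidic α-hydrogen gives the α-bromoenone with the halide on C10.

Step 17
Reactants: 28 tert-butyl (1S,6S)-3-bromo-6-[(tert-butyldimethylsilyl)oxy]-1-methyl-4-oxocyclohex-2-ene-1-carboxylate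
Product: 29 tert-butyl (1S,4S,6S)-3-bromo-6-[(tert-butyldimethylsilyl)oxy]-4-hydroxy-1-methylcyclohex-2-ene-1-carboxylate
Conditions: (R)-Me-CBS (20 mol%), catecholborane, toluene, −78 °C
Reagents that add atoms: none
Why: Reagent-controlled CBS reduction (bromovinyl side as the large group) sets C1 with the hydroxyl trans to the C3 silyloxy group and cis to the ester, the face needed for the later suprafacial transfer to C5.

**Union and completion**

Step 18
Reactants: 16 2-[(1R,5S)-5-[(tert-butyldimethylsilyl)oxy]-6-methylidene-4-oxobicyclo[3.2.1]oct-2-en-1-yl]acetic acid; 29 tert-butyl (1S,4S,6S)-3-bromo-6-[(tert-butyldimethylsilyl)oxy]-4-hydroxy-1-methylcyclohex-2-ene-1-carboxylate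
Product: 30 (1S,4S,5S)-2-bromo-4-(tert-butoxycarbonyl)-5-[(tert-butyldimethylsilyl)oxy]-4-methylcyclohex-2-en-1-yl 2-[(1R,5S)-5-[(tert-butyldimethylsilyl)oxy]-6-methylidene-4-oxobicyclo[3.2.1]oct-2-en-1-yl]acetate
Conditions: EDC·HCl, DMAP, CH2Cl2, 0 °C to rt
Reagents that add atoms: none
Why: Steglich esterification joins the two fragments with retention at C1.

Step 19
Reactants: 30 the fragment-joining allylic ester
Product: 33 19-tert-butyl 7-[2-(trimethylsilyl)ethyl] 10-bromo-3β,13-bis[(tert-butyldimethylsilyl)oxy]-12-oxo-9,10-seco-20-norgibberella-1(10),9(11),16-triene-7,19-dioate (C6 epimer mixture), via silyl ketene acetal 31 (not isolated), via Claisen acid 32 (not isolated)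
Conditions: LiN(SiMe3)2, Me3SiCl/Et3N, THF, −78 °C, then 65 °C; 1 M HCl work-up; crude acid, Me3SiCH2CH2OH, EDC·HCl, DMAP, CH2Cl2, rt
Reagents that add atoms: 2-(trimethylsilyl)ethanol C[Si](C)(C)CCO
Why: Ireland–Claisen rearrangement, in which only the acetate CH2 can be enolised (the enone is non-enolisable) and the suprafacial [3,3] shift forms C5–C6 on the face vacated by the C1–O bond, sets C5 from C1 and leaves the vinyl bromide at C10=C1; C6 forms as an epimer mixture that is corrected in step 21, and the freed C7 acid is capped as the fluoride-labile TMSE ester.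

Step 20
Reactants: 33 the 9,10-seco vinyl bromide diester
Product: 34 19-tert-butyl 7-[2-(trimethylsilyl)ethyl] 3β,13-bis[(tert-butyldimethylsilyl)oxy]-12-oxo-20-norgibberella-1(10),16-diene-7,19-dioate (C6 epimer mixture)
Conditions: Pd(OAc)2 (10 mol%), PPh3 (25 mol%), HCO2Na, Et4NCl, DMF, 80 °C
Reagents that add atoms: none
Why: Intramolecular reductive Heck cyclisation, in which zerovalent palladium inserts into the C10–Br bond, 5-exo syn-carbopalladation of the C9=C11 enone occurs from the exo face (anti to the C15–C16 bridge) and, with no syn β-hydrogen available, formate reduces the palladium enolate, closes ring B and sets C9.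

Step 21
Reactants: 34 the tetracyclic keto diester (C6 epimer mixture)
Product: 35 19-tert-butyl 7-[2-(trimethylsilyl)ethyl] 3β,13-bis[(tert-butyldimethylsilyl)oxy]-12-oxo-20-norgibberella-1(10),16-diene-7,19-dioate (6β-carboxylate)
Conditions: KOt-Bu (0.3 equiv), t-BuOH/THF, 0 °C to rt; AcOH
Reagents that add atoms: none
Why: Thermodynamic enolate equilibration at C6 places the C7 ester trans to the quaternary C4 (natural 6β), and no other stereocentre is epimerisable under these conditions.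

Step 22
Reactants: 35 the 6β keto diester
Product: 37 7-[2-(trimethylsilyl)ethyl] hydrogen 3β,13-bis[(tert-butyldimethylsilyl)oxy]-12-oxo-20-norgibberella-1(10),16-diene-7,19-dioate (free C19 acid), via trimethylsilyl ester 36 (not isolated)
Conditions: Me3SiOTf, 2,6-lutidine, CH2Cl2, 0 °C; aq. citric acid work-up
Reagents that add atoms: none
Why: Silyl-triflate-mediated tert-butyl ester cleavage (loss of isobutene to the silyl ester, hydrolysed on work-up) frees the C19 acid without base and leaves the TMSE ester and TBS ethers intact, the C12 ketone being recovered unchanged after the acidic work-up.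

Step 23
Reactants: 37 the C19 acid
Product: 38 2-(trimethylsilyl)ethyl 3β,13-bis[(tert-butyldimethylsilyl)oxy]-12-oxo-1β-(phenylselanyl)-20-norgibberell-16-en-7-oate 19,10-lactone
Conditions: N-(phenylselanyl)phthalimide, CSA (cat.), CH2Cl2, 0 °C
Reagents that add atoms: N-(phenylselanyl)phthalimide O=C1c2ccccc2C(=O)N1[Se]c1ccccc1
Why: Selenolactonisation, in which the seleniranium ion on the β face of C1=C10 is opened at the more substituted C10 by the α-oriented C19 acid (5-exo, anti addition), sets the C10–O centre and the 19,10-lactone; the esterified C7 carboxyl and the C12 ketone offer no competing nucleophile, and reversible selenenylation of the C16 methylene has no internal nucleophile to trap it.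

Step 24
Reactants: 38 the 1β-phenylselanyl lactone
Product: 39 2-(trimethylsilyl)ethyl 3β,13-bis[(tert-butyldimethylsilyl)oxy]-12-oxo-20-norgibberella-1,16-dien-7-oate 19,10-lactone
Conditions: 30% H2O2, pyridine, CH2Cl2, 0 °C to rt
Reagents that add atoms: none
Why: Selenoxide syn-elimination can only take the 2β-hydrogen (C10 has none) and so gives the C1=C2 alkene of the allylic lactone.

Step 25
Reactants: 39 the 12-oxo ene-lactone
Product: 40 2-(trimethylsilyl)ethyl 3β,13-bis[(tert-butyldimethylsilyl)oxy]-12α-hydroxy-20-norgibberella-1,16-dien-7-oate 19,10-lactone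
Conditions: LiBH(s-Bu)3, THF, −78 °C; AcOH
Reagents that add atoms: none
Why: Bulky-hydride ketone reduction in which the α face of C12 (the axial direction on ring C) is blocked by the 1,3-syn C9–C10 bond and the lactone oxygen, so hydride arrives along the equatorial trajectory on the side of the C15–C16 bridge and gives the axial 12α-alcohol syn to C10 and anti to the C13–C16 bond, while esters and lactone survive at −78 °C.

Step 26
Reactants: 40 2-(trimethylsilyl)ethyl 3β,13-bis[(tert-butyldimethylsilyl)oxy]-12α-hydroxy-20-norgibberella-1,16-dien-7-oate 19,10-lactone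
Product: 41 3β,12α,13-trihydroxy-20-norgibberella-1,16-diene-7,19-dioic acid 19,10-lactone (the target, a 12-hydroxygibberellic acid)
Conditions: Bu4NF/AcOH (1:1), THF, 0 to 40 °C
Reagents that add atoms: none
Why: Buffered fluoride removes both TBS ethers and fragments the TMSE ester (loss of ethene) under near-neutral conditions, avoiding lactone migration and C3 retro-aldol epimerisation.

**Compound list**
1 | cyclohexane-1,3-dione | O=C1CCCC(=O)C1 | starting material
2 | 3-ethoxycyclohex-2-en-1-one | CCOC1=CC(=O)CCC1 | intermediate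
3 | 3-bromoprop-1-yne | C#CCBr | starting material
4 | prop-2-yn-1-ylmagnesium bromide | C#CC[Mg]Br | intermediate
5 | 3-ethoxy-1-(prop-2-yn-1-yl)cyclohex-2-en-1-ol (racemic) | CCOC1=CC(O)(CC#C)CCC1 | intermediate
6 | 3-(prop-2-yn-1-yl)cyclohex-2-en-1-one | O=C1CCCC(CC#C)=C1 | intermediate
7 | (1R)-3-(prop-2-yn-1-yl)cyclohex-2-en-1-ol | O[C@@H]1CCCC(CC#C)=C1 | intermediate
8 | 1,1,1-trimethoxyethane | CC(OC)(OC)OC | starting material
9 | (1R)-1-[(1-methoxyethenyl)oxy]-3-(prop-2-yn-1-yl)cyclohex-2-ene | C=C(OC)O[C@@H]1CCCC(CC#C)=C1 | intermediate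
10 | methyl 2-[(1S)-1-(prop-2-yn-1-yl)cyclohex-2-en-1-yl]acetate | C#CC[C@]1(CC(=O)OC)CCCC=C1 | intermediate
11 | methyl 2-[(1S)-4-oxo-1-(prop-2-yn-1-yl)cyclohex-2-en-1-yl]acetate | C#CC[C@]1(CC(=O)OC)CCC(=O)C=C1 | intermediate
12 | methyl 2-[(1S)-4-[(tert-butyldimethylsilyl)oxy]-1-(prop-2-yn-1-yl)cyclohexa-2,4-dien-1-yl]acetate | C#CC[C@]1(CC(=O)OC)CC=C(O[Si](C)(C)C(C)(C)C)C=C1 | intermediate
13 | methyl 2-[(1R,5RS)-5-[(tert-butyldimethylsilyl)oxy]-4-oxo-1-(prop-2-yn-1-yl)cyclohex-2-en-1-yl]acetate (C5 epimer mixture) | C#CC[C@]1(CC(=O)OC)CC(O[Si](C)(C)C(C)(C)C)C(=O)C=C1 | intermediate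
14 | methyl 2-[(1R)-4,5-bis[(tert-butyldimethylsilyl)oxy]-1-(prop-2-yn-1-yl)cyclohexa-2,4-dien-1-yl]acetate | C#CC[C@]1(CC(=O)OC)CC(O[Si](C)(C)C(C)(C)C)=C(O[Si](C)(C)C(C)(C)C)C=C1 | intermediate
15 | methyl 2-[(1R,5S)-5-[(tert-butyldimethylsilyl)oxy]-6-methylidene-4-oxobicyclo[3.2.1]oct-2-en-1-yl]acetate | C=C1C[C@@]2(C[C@@]1(O[Si](C)(C)C(C)(C)C)C(=O)C=C2)CC(=O)OC | intermediate
16 | 2-[(1R,5S)-5-[(tert-butyldimethylsilyl)oxy]-6-methylidene-4-oxobicyclo[3.2.1]oct-2-en-1-yl]acetic acid | C=C1C[C@@]2(C[C@@]1(O[Si](C)(C)C(C)(C)C)C(=O)C=C2)CC(=O)O | intermediate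
17 | (3E)-4-methoxybut-3-en-2-one | CO/C=C/C(C)=O | starting material
18 | (E)-1-methoxy-3-(trimethylsilyloxy)buta-1,3-diene | CO/C=C/C(=C)O[Si](C)(C)C | intermediate
19 | 2-methylprop-2-enoyl chloride | C=C(C)C(Cl)=O | starting material
20 | tert-butyl 2-methylprop-2-enoate | C=C(C)C(=O)OC(C)(C)C | intermediate
21 | tert-butyl 2-methoxy-1-methyl-4-[(trimethylsilyl)oxy]cyclohex-3-ene-1-carboxylate (racemic, diastereomer mixture) | COC1C=C(O[Si](C)(C)C)CCC1(C)C(=O)OC(C)(C)C | intermediate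
22 | tert-butyl 1-methyl-4-oxocyclohex-2-ene-1-carboxylate (racemic) | O=C1C=CC(C)(C(=O)OC(C)(C)C)CC1 | intermediate
23 | tert-butyl 1-methyl-4-oxocyclohexa-2,5-diene-1-carboxylate | O=C1C=CC(C)(C(=O)OC(C)(C)C)C=C1 | intermediate
24 | tert-butyl (1R,6S)-1-methyl-4-oxo-6-(4,4,5,5-tetramethyl-1,3,2-dioxaborolan-2-yl)cyclohex-2-ene-1-carboxylate | O=C1C[C@H](B2OC(C)(C)C(C)(C)O2)[C@@](C)(C(=O)OC(C)(C)C)C=C1 | intermediate
25 | tert-butyl (1S,6S)-6-hydroxy-1-methyl-4-oxocyclohex-2-ene-1-carboxylate | O=C1C[C@H](O)[C@@](C)(C(=O)OC(C)(C)C)C=C1 | intermediate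
26 | tert-butyl (1S,6S)-6-[(tert-butyldimethylsilyl)oxy]-1-methyl-4-oxocyclohex-2-ene-1-carboxylate | O=C1C[C@H](O[Si](C)(C)C(C)(C)C)[C@@](C)(C(=O)OC(C)(C)C)C=C1 | intermediate
27 | tert-butyl 2,3-dibromo-6-[(tert-butyldimethylsilyl)oxy]-1-methyl-4-oxocyclohexane-1-carboxylate (C1, C6 as in 26; bromide epimers) | O=C1C[C@H](O[Si](C)(C)C(C)(C)C)[C@@](C)(C(=O)OC(C)(C)C)C(Br)C1Br | intermediate
28 | tert-butyl (1S,6S)-3-bromo-6-[(tert-butyldimethylsilyl)oxy]-1-methyl-4-oxocyclohex-2-ene-1-carboxylate | O=C1C[C@H](O[Si](C)(C)C(C)(C)C)[C@@](C)(C(=O)OC(C)(C)C)C=C1Br | intermediate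
29 | tert-butyl (1S,4S,6S)-3-bromo-6-[(tert-butyldimethylsilyl)oxy]-4-hydroxy-1-methylcyclohex-2-ene-1-carboxylate | O[C@H]1C[C@H](O[Si](C)(C)C(C)(C)C)[C@@](C)(C(=O)OC(C)(C)C)C=C1Br | intermediate
30 | (1S,4S,5S)-2-bromo-4-(tert-butoxycarbonyl)-5-[(tert-butyldimethylsilyl)oxy]-4-methylcyclohex-2-en-1-yl 2-[(1R,5S)-5-[(tert-butyldimethylsilyl)oxy]-6-methylidene-4-oxobicyclo[3.2.1]oct-2-en-1-yl]acetate | C=C1C[C@@]2(C[C@@]1(O[Si](C)(C)C(C)(C)C)C(=O)C=C2)CC(=O)O[C@H]1C[C@H](O[Si](C)(C)C(C)(C)C)[C@@](C)(C(=O)OC(C)(C)C)C=C1Br | intermediate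
31 | O-trimethylsilyl ketene acetal of 30 (C6=C7(OSiMe3)–O–C1, E/Z mixture) | C=C1C[C@@]2(C[C@@]1(O[Si](C)(C)C(C)(C)C)C(=O)C=C2)C=C(O[Si](C)(C)C)O[C@H]1C[C@H](O[Si](C)(C)C(C)(C)C)[C@@](C)(C(=O)OC(C)(C)C)C=C1Br | intermediate
32 | 19-tert-butyl hydrogen 10-bromo-3β,13-bis[(tert-butyldimethylsilyl)oxy]-12-oxo-9,10-seco-20-norgibberella-1(10),9(11),16-triene-7,19-dioate (free C7 acid, C6 epimer mixture) | C=C1C[C@@]2(C[C@@]1(O[Si](C)(C)C(C)(C)C)C(=O)C=C2)C(C(=O)O)[C@H]1C(Br)=CC[C@H](O[Si](C)(C)C(C)(C)C)[C@@]1(C)C(=O)OC(C)(C)C | intermediate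
33 | 19-tert-butyl 7-[2-(trimethylsilyl)ethyl] 10-bromo-3β,13-bis[(tert-butyldimethylsilyl)oxy]-12-oxo-9,10-seco-20-norgibberella-1(10),9(11),16-triene-7,19-dioate (C6 epimer mixture) | C=C1C[C@@]2(C[C@@]1(O[Si](C)(C)C(C)(C)C)C(=O)C=C2)C(C(=O)OCC[Si](C)(C)C)[C@H]1C(Br)=CC[C@H](O[Si](C)(C)C(C)(C)C)[C@@]1(C)C(=O)OC(C)(C)C | intermediate
34 | 19-tert-butyl 7-[2-(trimethylsilyl)ethyl] 3β,13-bis[(tert-butyldimethylsilyl)oxy]-12-oxo-20-norgibberella-1(10),16-diene-7,19-dioate (C6 epimer mixture) | C=C1C[C@]23C[C@@]1(O[Si](C)(C)C(C)(C)C)C(=O)C[C@H]2C1=CC[C@H](O[Si](C)(C)C(C)(C)C)[C@@](C)(C(=O)OC(C)(C)C)[C@H]1C3C(=O)OCC[Si](C)(C)C | intermediate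
35 | 19-tert-butyl 7-[2-(trimethylsilyl)ethyl] 3β,13-bis[(tert-butyldimethylsilyl)oxy]-12-oxo-20-norgibberella-1(10),16-diene-7,19-dioate (6β-carboxylate) | C=C1C[C@]23C[C@@]1(O[Si](C)(C)C(C)(C)C)C(=O)C[C@H]2C1=CC[C@H](O[Si](C)(C)C(C)(C)C)[C@@](C)(C(=O)OC(C)(C)C)[C@H]1[C@@H]3C(=O)OCC[Si](C)(C)C | intermediate
36 | 19-trimethylsilyl 7-[2-(trimethylsilyl)ethyl] 3β,13-bis[(tert-butyldimethylsilyl)oxy]-12-oxo-20-norgibberella-1(10),16-diene-7,19-dioate | C=C1C[C@]23C[C@@]1(O[Si](C)(C)C(C)(C)C)C(=O)C[C@H]2C1=CC[C@H](O[Si](C)(C)C(C)(C)C)[C@@](C)(C(=O)O[Si](C)(C)C)[C@H]1[C@@H]3C(=O)OCC[Si](C)(C)C | intermediate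
37 | 7-[2-(trimethylsilyl)ethyl] hydrogen 3β,13-bis[(tert-butyldimethylsilyl)oxy]-12-oxo-20-norgibberella-1(10),16-diene-7,19-dioate (free C19 acid) | C=C1C[C@]23C[C@@]1(O[Si](C)(C)C(C)(C)C)C(=O)C[C@H]2C1=CC[C@H](O[Si](C)(C)C(C)(C)C)[C@@](C)(C(=O)O)[C@H]1[C@@H]3C(=O)OCC[Si](C)(C)C | intermediate
38 | 2-(trimethylsilyl)ethyl 3β,13-bis[(tert-butyldimethylsilyl)oxy]-12-oxo-1β-(phenylselanyl)-20-norgibberell-16-en-7-oate 19,10-lactone | C=C1C[C@]23C[C@@]1(O[Si](C)(C)C(C)(C)C)C(=O)C[C@H]2[C@@]12[C@H]([Se]c4ccccc4)C[C@H](O[Si](C)(C)C(C)(C)C)[C@@](C)(C(=O)O1)[C@H]2[C@@H]3C(=O)OCC[Si](C)(C)C | intermediate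
39 | 2-(trimethylsilyl)ethyl 3β,13-bis[(tert-butyldimethylsilyl)oxy]-12-oxo-20-norgibberella-1,16-dien-7-oate 19,10-lactone | C=C1C[C@]23C[C@@]1(O[Si](C)(C)C(C)(C)C)C(=O)C[C@H]2[C@@]12C=C[C@H](O[Si](C)(C)C(C)(C)C)[C@@](C)(C(=O)O1)[C@H]2[C@@H]3C(=O)OCC[Si](C)(C)C | intermediate
40 | 2-(trimethylsilyl)ethyl 3β,13-bis[(tert-butyldimethylsilyl)oxy]-12α-hydroxy-20-norgibberella-1,16-dien-7-oate 19,10-lactone | C=C1C[C@]23C[C@@]1(O[Si](C)(C)C(C)(C)C)[C@@H](O)C[C@H]2[C@@]12C=C[C@H](O[Si](C)(C)C(C)(C)C)[C@@](C)(C(=O)O1)[C@H]2[C@@H]3C(=O)OCC[Si](C)(C)C | intermediate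
41 | 3β,12α,13-trihydroxy-20-norgibberella-1,16-diene-7,19-dioic acid 19,10-lactone (12-hydroxygibberellic acid) | C=C1C[C@]23C[C@@]1(O)[C@@H](O)C[C@H]2[C@@]12C=C[C@H](O)[C@@](C)(C(=O)O1)[C@H]2[C@@H]3C(=O)O | target

**Step count and risks**

Total steps: 26. Longest linear sequence: 17 steps (steps 1–8 then 18–26; the ring A line 9, 11–17 then 18–26 is equally long).

Step 7 (the new gold cyclisation) may fail through attack by C12 (6-exo, bicyclo[2.2.2]) or methanolysis of the enediol ether before cyclisation. The fallback uses known chemistry, sets out from 13 and returns at 15. Markovnikov hydrobromination of the terminal alkyne (B-bromo-9-BBN, CH2Cl2, 0 °C; then AcOH) gives methyl 2-[(1R,5RS)-1-(2-bromoprop-2-en-1-yl)-5-[(tert-butyldimethylsilyl)oxy]-4-oxocyclohex-2-en-1-yl]acetate F1. Palladium-catalysed intramolecular ketone α-alkenylation (Pd(PPh3)4, PhOK, THF, 70 °C) through the only possible enolate (C13) then forms the C13–C16 bond and gives 15.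

Step 19 (Ireland–Claisen) forms a bond between two neopentyl-type carbons, so the silyl ketene acetal may decompose before it rearranges. The fallback reverses the bond order, sets out from 16 and 29 and returns at 34. Acid 16 is esterified (Me3SiCH2CH2OH, EDC·HCl, DMAP) to 2-(trimethylsilyl)ethyl 2-[(1R,5S)-5-[(tert-butyldimethylsilyl)oxy]-6-methylidene-4-oxobicyclo[3.2.1]oct-2-en-1-yl]acetate F2. Alcohol 29 is converted by Miyaura borylation (B2pin2, PdCl2(dppf), KOAc, dioxane, 80 °C) into tert-butyl (1S,4S,6S)-6-[(tert-butyldimethylsilyl)oxy]-4-hydroxy-1-methyl-3-(4,4,5,5-tetramethyl-1,3,2-dioxaborolan-2-yl)cyclohex-2-ene-1-carboxylate F3. Rhodium-catalysed 1,4-addition ([Rh(cod)OH]2, dioxane/H2O, 40 °C) of this boronate to the enone ester, from the exo face, makes C9–C10 and gives 19-tert-butyl 7-[2-(trimethylsilyl)ethyl] 3β,13-bis[(tert-butyldimethylsilyl)oxy]-1α-hydroxy-12-oxo-5,6-seco-20-norgibberella-5(10),16-diene-7,19-dioate F4. Acylation (ClCO2Me, pyridine) gives 19-tert-butyl 7-[2-(trimethylsilyl)ethyl] 3β,13-bis[(tert-butyldimethylsilyl)oxy]-1α-(methoxycarbonyloxy)-12-oxo-5,6-seco-20-norgibberella-5(10),16-diene-7,19-dioate F5. Intramolecular Tsuji–Trost alkylation (LiN(SiMe3)2 2.2 equiv, Pd(PPh3)4, THF) then closes C5–C6 by ionisation anti to the carbonate and outer-sphere enolate attack anti to palladium (net retention, alkene shifting to C1=C10), giving 34.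

Step 20 (reductive Heck) may suffer hydrodebromination or attack on the endo face. The fallback sets out from 33 and returns at 34: a tin hydride radical chain (Bu3SnH, AIBN, benzene, 80 °C) generates the C10 vinyl radical, which adds 5-exo to the enone β-carbon C9 and is quenched at C11. This fallback makes no new compound (F0).

Further compounds
F1 | step 7 | methyl 2-[(1R,5RS)-1-(2-bromoprop-2-en-1-yl)-5-[(tert-butyldimethylsilyl)oxy]-4-oxocyclohex-2-en-1-yl]acetate | C=C(Br)C[C@]1(CC(=O)OC)CC(O[Si](C)(C)C(C)(C)C)C(=O)C=C1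
F2 | step 19 | 2-(trimethylsilyl)ethyl 2-[(1R,5S)-5-[(tert-butyldimethylsilyl)oxy]-6-methylidene-4-oxobicyclo[3.2.1]oct-2-en-1-yl]acetate | C=C1C[C@@]2(C[C@@]1(O[Si](C)(C)C(C)(C)C)C(=O)C=C2)CC(=O)OCC[Si](C)(C)C
F3 | step 19 | tert-butyl (1S,4S,6S)-6-[(tert-butyldimethylsilyl)oxy]-4-hydroxy-1-methyl-3-(4,4,5,5-tetramethyl-1,3,2-dioxaborolan-2-yl)cyclohex-2-ene-1-carboxylate | O[C@H]1C[C@H](O[Si](C)(C)C(C)(C)C)[C@@](C)(C(=O)OC(C)(C)C)C=C1B1OC(C)(C)C(C)(C)O1
F4 | step 19 | 19-tert-butyl 7-[2-(trimethylsilyl)ethyl] 3β,13-bis[(tert-butyldimethylsilyl)oxy]-1α-hydroxy-12-oxo-5,6-seco-20-norgibberella-5(10),16-diene-7,19-dioate | C=C1C[C@]2(CC(=O)OCC[Si](C)(C)C)C[C@@]1(O[Si](C)(C)C(C)(C)C)C(=O)C[C@H]2C1=C[C@](C)(C(=O)OC(C)(C)C)[C@@H](O[Si](C)(C)C(C)(C)C)C[C@@H]1O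
F5 | step 19 | 19-tert-butyl 7-[2-(trimethylsilyl)ethyl] 3β,13-bis[(tert-butyldimethylsilyl)oxy]-1α-(methoxycarbonyloxy)-12-oxo-5,6-seco-20-norgibberella-5(10),16-diene-7,19-dioate | C=C1C[C@]2(CC(=O)OCC[Si](C)(C)C)C[C@@]1(O[Si](C)(C)C(C)(C)C)C(=O)C[C@H]2C1=C[C@](C)(C(=O)OC(C)(C)C)[C@@H](O[Si](C)(C)C(C)(C)C)C[C@@H]1OC(=O)OC
F0 | step 20 | none | none
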